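The numbers in the tables were generated by integration with constants of no real substance; the scatter is artificial.

Of the L and X together at the last reading (20.0 h) of the red and teal runs, L held 21.1 %, and I carried this end share of L in L + X to the next flasks.

all flasks: E 31 mM

| charge | Q | remark | time |
|---|---|---|---|
| grey | 22 mM | run made earlier |  |
| red | 33 mM | run made earlier |  |
| teal | 41 mM | run made earlier |  |
| alpha | 37.2 mM |  | 25 h |
| eta | 25.0 mM |  | 6.0 h |

| run | time / h | L / % | X / % |
|---|---|---|---|
| grey | 1.33 | 23.8 | 6.3 |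
| grey | 2.50 | 25.2 | 14.3 |
| grey | 5.00 | 19.8 | 28.7 |
| grey | 10.0 | 14.2 | 39.9 |
| grey | 20.0 | 10.3 | 40.9 |
| red | 4.00 | 29.0 | 30.1 |
| red | 8.00 | 19.7 | 46.5 |
| red | 10.0 | 18.3 | 49.6 |
| red | 15.0 | 15.0 | 53.8 |
| red | 20.0 | 14.2 | 54.0 |
| teal | 1.33 | 36.5 | 9.9 |
| teal | 2.50 | 36.9 | 21.9 |
| teal | 5.00 | 27.8 | 40.9 |
| teal | 10.0 | 18.1 | 55.7 |
| teal | 20.0 | 16.3 | 60.2 |

(standard deviation of a reading: 0.5 percentage points)

- what was read earlier has a scatter of 0.5 percentage points, one standard deviation

1. which one finishes higher in amount of L, in percent of the E charged ("neither" within 2 percentage points) (alpha / eta / neither)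
2. amount of L at the end, in percent of the E charged, alpha
3. amount of L at the end, in percent of the E charged, eta

I treated L and X as one pool and kept the books on Q. L + X at the last reading rose from 68.2 % in red to 76.5 % in teal, although red's Q was already above its E, so I took Q as the limiting reagent and counted one Q per L.

Alpha, with the pool at the last reading interpolated between red and teal and taken for its end:

Q charged: 37.2 mM
into L + X: 72.6 % of E, or 22.5 mM
not found in L or X: 14.7 mM
L at the end share: 15.3 %

Eta stops early. Grey's share was 40.8 % at 5.00 h and 26.2 % at 10.0 h, so I could not use the end share.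

share at 6.0 h, interpolated: 37.9 %
grey pool at 6.0 h, interpolated: 49.6 %
teal pool at 6.0 h, interpolated: 69.7 %
eta's pool, between grey and teal: 52.8 %
L: 20.0 %

So I put eta higher: its pool was smaller than alpha's, but its share was above the end share. The forecast said eta, with 14.8 % for alpha, below my 15.3 %, and 20 % for eta: “Eta should therefore finish higher, because it is stopped before L has relaxed.”

The flask gave eta, with 14.8 % for alpha and 19.8 % for eta.

    E + Q → L + Z (k = 19.0 M⁻¹ h⁻¹)
    L ⇌ X (K = 3.80, k = 0.310 h⁻¹)
    L ⇌ G (K = 2.20, k = 0.0250 h⁻¹)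
    2 Q → J (k = 4.80 M⁻¹ h⁻¹)

Neither flask had come to rest. Alpha's share of L was 20.5 % at 25.0 h and 20.8 % at 250 h, yet its L still fell to 12.1 % as G rose from 10.6 % to 25.9 %. Eta's share went from 36.6 % at 6.00 h to 20.4 % at 60.0 h; the end share on its L + X then gives 10.7 %. At 60.0 h eta held 10.4 % of L and 13.3 % of G.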